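The earlier runs and the new flask were computed from invented constants; noise was put on by code.

The question is how this flask, charged with 1.50 M of reagent, shares its substrate between target and uncatalysed product, so I look for a number from which the clock drops out.

| flask | substrate | reagent | free catalyst | remark | time |
|---|---|---|---|---|---|
| Saturday's | 1 M | 1.5 M | 5 mM | the very flask that is asked about, followed so far |  |
| Wednesday's | 1 M | 1 M | 5 mM | run made earlier |  |
| flask | 1.0 M | 1.50 M | 5.0 mM |  | 1.5 h |

| run | time / min | target / % | uncatalysed product / % |
|---|---|---|---|
| Saturday's | 5.00 | 3.4 | 7.2 |
| Saturday's | 10.0 | 9.8 | 11.5 |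
| Saturday's | 15.0 | 16.6 | 16.2 |
| Saturday's | 20.0 | 21.7 | 19.2 |
| Wednesday's | 25.0 | 23.1 | 14.4 |
| Wednesday's | 50.0 | 39.4 | 20.1 |
| Wednesday's | 60.0 | 43.6 | 21.7 |
| Wednesday's | 90.0 | 52.6 | 23.1 |

(each reading ± 0.3 percentage points)

- ratio of target to uncatalysed product at 40 s
- ratio of target to uncatalysed product at 1.5 h
- which of target and uncatalysed product there is more of at 1.5 h

- what may be going on: substrate + free catalyst <-> free catalyst + open intermediate; free catalyst + open intermediate <-> catalyst intermediate; reagent + catalyst intermediate -> free catalyst + target; substrate + reagent -> uncatalysed product

Substrate opens under the free catalyst and the open intermediate binds it as catalyst intermediate. Reagent then meets catalyst intermediate to give target, or meets substrate directly to give uncatalysed product. I set these two rates against each other: their quotient is target gained per uncatalysed product gained, with no time interval in it, and the [reagent] written in both rates cancels, leaving [catalyst intermediate]/[substrate] times a ratio of rate constants. That [catalyst intermediate]/[substrate] may drift during a run and may differ with the reagent charge, so carrying the quotient from Wednesday's run to Saturday's is an assumption of my reckoning and no more.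

Wednesday's readings from 25.0 min to 90.0 min give 3.39 for what I call the split, the target gained per uncatalysed product gained over one interval, a selectivity factor read from readings. Saturday's flask at 20.0 min still has 59.1% of its substrate unturned into either product. If that whole remainder passes at this split, my reckoning for the final ratio is 2.06.

The forecast gives 0.014 at 40 s, 2.5 at 1.5 h and target ahead, holding that “substrate is about 0.6 of the remaining pool”; its late ratio is higher than mine.

The flask gives 0.0895 and 1.80, with target ahead.

    substrate + free catalyst ⇌ free catalyst + open intermediate (K = 0.600, k = 0.147 M⁻¹ s⁻¹)
    free catalyst + open intermediate ⇌ catalyst intermediate (K = 1.89 M⁻¹, k = 0.759 M⁻¹ s⁻¹)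
    reagent + catalyst intermediate → free catalyst + target (k = 0.259 M⁻¹ s⁻¹)
    substrate + reagent → uncatalysed product (k = 1.81 × 10⁻⁴ M⁻¹ s⁻¹)

Between 20.0 min and 1.50 h Saturday's flask gains 36 percentage points of target against 13 points of uncatalysed product, a split of 2.81, which is less than Wednesday's 3.39. The neighbour charged with 0.38 M of reagent holds 25.8% of target and 8.99% of uncatalysed product at 1.50 h, a split counted from the start of 2.87.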